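## Retrosynthetic overview

Indenone numbering is used for the bicyclic ketone: C-4 ketone, C-5 and C-6 enone carbons, C-7 methylene, C-7a and C-3a ring-fusion carbons.

1. The cyclohexenone ring is disconnected last: 29 ⇒ (Z)-iodoalkenyl cyclobutanol 26. A nickel-catalysed two-carbon ring expansion turns the cyclobutane C-4/C-3a/C-7a/C-7 into the six-membered ring by inserting C-5=C-6 between C-4 and C-7.
2. Enabling feature: in the six-membered ring the ketone carbon C-4 and the methylene C-7 both sit on the cis-dimethylated edge C-3a–C-7a, so a strained cis-fused cyclobutanone is latent in it. C-7 is neopentyl (C-7a has no hydrogen), so an alkyl–metal bond at C-7 cannot undergo β-hydride elimination.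
3. 26 ⇒ propargylic cyclobutanol 22 by hydroxyl-directed anti-methallylmagnesiation/iodination (this fixes which alkyne carbon becomes C-5 and which C-6) and Markovnikov hydration; 22 ⇒ cyclobutanone 9 + chroman alkyne 20.
4. 9 ⇒ 1,2-dimethylcyclopentene + dichloroketene ([2+2], dechlorination, sulfoximine resolution). 20 ⇒ (S)-2-methylglycidol + a benzylic Grignard reagent, then epoxide, acetylide opening and Pd-catalysed aryl C–O closure of the chroman with retention.
5. Order of ring formation: cyclobutane on the preformed cyclopentane (step 1), dihydropyran ring of the chroman (step 9), cyclohexenone ring by expansion of the cyclobutane (step 13).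

Key step: step 13

Remark (assumption): carbon nucleophiles are taken to add to the cyclobutanone carbonyl from the face anti to the cyclopentane ring, and 8, 22, 24, 25, 26 and 27 are drawn accordingly; this carbinol carbon becomes the trigonal ketone carbon C-4 in step 13, so its configuration does not affect the outcome.

## Route

Step 1
Reactants: 1 1,2-dimethylcyclopentene; 2 trichloroacetyl chloride
Product: 4 rac-7,7-dichloro-1,5-dimethylbicyclo[3.2.0]heptan-6-one (cis-fused), via dichloroketene 3 (not isolated)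
Conditions: Zn–Cu couple, POCl3, Et2O, reflux
Reagents that add atoms: none
Why: Dichloroketene made by zinc dechlorination should add to the electron-rich tetrasubstituted alkene in a thermal [2+2] cycloaddition that is suprafacial on the alkene, which sets the two methyl-bearing ring-fusion carbons cis (racemic) and, the alkene being symmetric, raises no regiochemical question.

Step 2
Reactants: 4 rac-7,7-dichloro-1,5-dimethylbicyclo[3.2.0]heptan-6-one
Product: 5 rac-1,5-dimethylbicyclo[3.2.0]heptan-6-one
Conditions: Zn dust, AcOH, 70 °C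
Reagents that add atoms: none
Why: Reductive dechlorination of the α,α-dichloroketone by zinc in acetic acid proceeds through the zinc enolate and should leave the strained ketone and both quaternary centres untouched.

Step 3
Reactants: 5 rac-1,5-dimethylbicyclo[3.2.0]heptan-6-one; 6 (S)-N,S-dimethyl-S-phenylsulfoximine
Product: 8 (1S,5S,6R)-1,5-dimethyl-6-{[(S)-N-methyl-S-phenylsulfonimidoyl]methyl}bicyclo[3.2.0]heptan-6-ol, via lithiated sulfoximine 7 (not isolated)
Conditions: 6, n-BuLi, THF, −78 °C; then 5, −78 °C; H2O; chromatographic separation of the diastereomeric adducts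
Reagents that add atoms: none
Why: Sulfoximine-mediated ketone resolution: the α-lithiated enantiopure sulfoximine adds to the carbonyl of both enantiomers of 5 (1,2-addition) to give diastereomeric β-hydroxysulfoximines that should be separable on silica, and keeping the adduct of the (1S,5S)-ketone fixes the absolute configuration of the two quaternary carbons.

Step 4
Reactants: 8 (1S,5S,6R)-1,5-dimethyl-6-{[(S)-N-methyl-S-phenylsulfonimidoyl]methyl}bicyclo[3.2.0]heptan-6-ol
Product: 9 (1S,5S)-1,5-dimethylbicyclo[3.2.0]heptan-6-one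
Conditions: toluene, 120 °C (sealed tube); distillation
Reagents that add atoms: none
Why: Thermal retro-addition of the β-hydroxysulfoximine through a six-membered hydrogen-bonded transition state should release the enantiopure ketone and the reusable sulfoximine without touching the ring-fusion centres.

Step 5
Reactants: 10 2-bromo-5-methoxy-1,3-dimethylbenzene
Product: 11 2-bromo-1-(bromomethyl)-5-methoxy-3-methylbenzene
Conditions: NBS (1.0 equiv), AIBN (cat.), PhCF3, 80 °C
Reagents that add atoms: N-bromosuccinimide, O=C1CCC(=O)N1Br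
Why: Wohl–Ziegler benzylic bromination of one of two equivalent methyl groups should be clean because the ring position para to the methoxy group is already blocked by bromine and the aryl bromide is inert to the radical chain.

Step 6
Reactants: 11 2-bromo-1-(bromomethyl)-5-methoxy-3-methylbenzene; 12 (S)-2-methylglycidol
Product: 14 (2R)-4-(2-bromo-5-methoxy-3-methylphenyl)-2-methylbutane-1,2-diol, via benzylic Grignard reagent 13 (not isolated)
Conditions: Mg, Et2O, 0 °C; then added to 12 (pre-treated with i-PrMgCl, THF, −40 °C), CuI (10 mol%), −40 → 0 °C; H2O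
Reagents that add atoms: none
Why: Magnesium inserts selectively into the benzylic C–Br bond and the CuI-catalysed Grignard opening of the epoxide occurs at its unsubstituted CH2 carbon, so the quaternary stereocentre comes from the chiral pool with no bond to it made or broken (the descriptor changes to R only through priorities).

Step 7
Reactants: 14 (2R)-4-(2-bromo-5-methoxy-3-methylphenyl)-2-methylbutane-1,2-diol
Product: 16 (2R)-2-[2-(2-bromo-5-methoxy-3-methylphenyl)ethyl]-2-methyloxirane, via primary tosylate 15 (not isolated)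
Conditions: TsCl, Et3N, DMAP (cat.), CH2Cl2, 0 °C; then K2CO3, MeOH, rt
Reagents that add atoms: none
Why: Selective sulfonylation of the primary hydroxyl followed by intramolecular Williamson displacement by the tertiary alkoxide should give the terminal epoxide with the C–O bond at the stereocentre retained.

Step 8
Reactants: 16 (2R)-2-[2-(2-bromo-5-methoxy-3-methylphenyl)ethyl]-2-methyloxirane; 17 ethynyltrimethylsilane
Product: 19 (3R)-1-(2-bromo-5-methoxy-3-methylphenyl)-3-methyl-6-(trimethylsilyl)hex-5-yn-3-ol, via lithium silylacetylide 18 (not isolated)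
Conditions: 17, n-BuLi, THF, −78 °C; then BF3·OEt2, 16, −78 °C; H2O
Reagents that add atoms: none
Why: Boron-trifluoride-assisted SN2 opening of the epoxide by the lithium acetylide at the CH2 terminus should give the tertiary homopropargylic alcohol with the stereocentre untouched.

Step 9
Reactants: 19 (3R)-1-(2-bromo-5-methoxy-3-methylphenyl)-3-methyl-6-(trimethylsilyl)hex-5-yn-3-ol
Product: 20 trimethyl{3-[(2R)-6-methoxy-2,8-dimethyl-3,4-dihydro-2H-chromen-2-yl]prop-1-yn-1-yl}silane
Conditions: Pd(OAc)2 (5 mol%), 2-(di-tert-butylphosphino)-1,1′-binaphthyl (6 mol%), Cs2CO3, toluene, 80 °C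
Reagents that add atoms: none
Why: Palladium-catalysed intramolecular aryl C–O coupling (Buchwald–Hartwig etherification) of the tertiary alcohol, which has no carbinol hydrogen for β-hydride elimination, should close the dihydropyran ring, and since only the aryl C–O bond is formed the configuration at the carbinol carbon is retained.

Step 10
Reactants: 20 trimethyl{3-[(2R)-6-methoxy-2,8-dimethyl-3,4-dihydro-2H-chromen-2-yl]prop-1-yn-1-yl}silane; 9 (1S,5S)-1,5-dimethylbicyclo[3.2.0]heptan-6-one
Product: 22 (1S,5S,6S)-6-{3-[(2R)-6-methoxy-2,8-dimethyl-3,4-dihydro-2H-chromen-2-yl]prop-1-yn-1-yl}-1,5-dimethylbicyclo[3.2.0]heptan-6-ol, via lithium acetylide 21 (not isolated)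
Conditions: MeLi·LiBr, THF, 0 °C → rt; then 9, −78 → −40 °C; H2O
Reagents that add atoms: none
Why: Methyllithium cleaves the alkynyl–silicon bond to the slim lithium acetylide, which should add to the strained but hindered cyclobutanone carbonyl (1,2-addition) without touching C-3a or C-7a.

Step 11
Reactants: 22 (1S,5S,6S)-6-{3-[(2R)-6-methoxy-2,8-dimethyl-3,4-dihydro-2H-chromen-2-yl]prop-1-yn-1-yl}-1,5-dimethylbicyclo[3.2.0]heptan-6-ol; 23 (2-methylallyl)magnesium chloride
Product: 25 (1S,5S,6R)-6-{(4Z)-5-iodo-6-[(2R)-6-methoxy-2,8-dimethyl-3,4-dihydro-2H-chromen-2-yl]-2-methylhexa-1,4-dien-4-yl}-1,5-dimethylbicyclo[3.2.0]heptan-6-ol, via alkenylmagnesium chelate 24 (not isolated)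
Conditions: 23 (3 equiv), CuI (10 mol%), THF–toluene, 60 °C; then I2, −40 → 0 °C; H2O
Reagents that add atoms: iodine, II
Why: Hydroxyl-directed anti-carbomagnesiation of a propargylic alcohol: the magnesium alkoxide delivers the methallyl group to the proximal alkyne carbon and holds magnesium on the distal carbon in a five-membered chelate, and iodinolysis with retention should give the (Z)-iodoalkene with iodine cis to the carbinol carbon, which fixes the future C-5 and C-6 and the geometry needed for the nickelacycle.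

Step 12
Reactants: 25 (1S,5S,6R)-6-{(4Z)-5-iodo-6-[(2R)-6-methoxy-2,8-dimethyl-3,4-dihydro-2H-chromen-2-yl]-2-methylhexa-1,4-dien-4-yl}-1,5-dimethylbicyclo[3.2.0]heptan-6-ol
Product: 26 (4Z)-4-[(1S,5S,6R)-6-hydroxy-1,5-dimethylbicyclo[3.2.0]heptan-6-yl]-5-iodo-6-[(2R)-6-methoxy-2,8-dimethyl-3,4-dihydro-2H-chromen-2-yl]-2-methylhex-4-en-2-ol
Conditions: Co(acac)2 (20 mol%), PhSiH3, O2 (1 atm), i-PrOH–THF, rt
Reagents that add atoms: dioxygen, O=O
Why: Mukaiyama hydration: hydrogen-atom transfer from a cobalt hydride to the 1,1-disubstituted alkene gives the tertiary radical, which is trapped by dioxygen and reduced to the Markovnikov tertiary alcohol, while the hindered tetrasubstituted iodoalkene should not react.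

Step 13
Reactants: 26 (4Z)-4-[(1S,5S,6R)-6-hydroxy-1,5-dimethylbicyclo[3.2.0]heptan-6-yl]-5-iodo-6-[(2R)-6-methoxy-2,8-dimethyl-3,4-dihydro-2H-chromen-2-yl]-2-methylhex-4-en-2-ol
Product: 29 (3aS,7aS)-5-(2-hydroxy-2-methylpropyl)-6-{[(2R)-6-methoxy-2,8-dimethyl-3,4-dihydro-2H-chromen-2-yl]methyl}-3a,7a-dimethyl-1,2,3,3a,7,7a-hexahydro-4H-inden-4-one, via oxanickelacyclopentene 27 (not isolated), via nickelacycloheptenone 28 (not isolated)
Conditions: Ni(cod)2 (10 mol%), PCy3 (20 mol%), Cs2CO3 (1.5 equiv), toluene, 80 °C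
Reagents that add atoms: none
Why: Proposed new method: zerovalent nickel should insert into the alkenyl C–I bond of 26 and, with carbonate as base, the neighbouring tertiary cyclobutanolate should displace iodide on divalent nickel to give the spiro oxanickelacyclopentene 27, which is the intermediate that the known nickel-catalysed insertion of alkynes into cyclobutanones reaches by oxidative cyclisation but is entered here with C-5 and C-6 already assigned by step 11; the closest known reaction types are that nickel-catalysed cyclobutanone–alkyne [4+2] ring expansion and the palladium-catalysed arylation and alkenylation of tert-cyclobutanols with C–C cleavage. Strain-driven β-carbon elimination then cuts the C-4–C-7 bond to give the seven-membered nickelacycle 28, and C(sp3)–C(sp2) reductive elimination forms the C-6–C-7 bond and returns zerovalent nickel, so the six-membered ring closes by reductive elimination from a nickelacycloheptenone as a two-carbon ring expansion (four- to six-membered) in which C-5=C-6 is inserted between C-4 and C-7. No stereocentre is created: the cleaved C-4–C-7 bond involves neither C-3a nor C-7a, and the carbinol carbon becomes the trigonal ketone carbon C-4, so the resolved configuration of 9 is carried into 29 unchanged. The step needs cleavage of the bond from C-4 to the methylene C-7 and not to the quaternary C-3a, which is secured because β-carbon elimination avoids forming a tertiary alkyl–nickel bond, and it needs the alkyl–nickel species to live until reductive elimination, which is secured by C-7 being neopentyl (C-7a bears no hydrogen, so β-hydride elimination is impossible). It also needs the aryl ether and the stereocentre of the chroman to survive, which is secured because nickel sits only on C-6 and C-7, never on the methylene beside the chroman carbon, and because carbonate in toluene should not form the dienolate that could expel the aryloxide.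

## Compound list

1 | 1,2-dimethylcyclopentene | CC1=C(C)CCC1 | starting material
2 | trichloroacetyl chloride | ClC(=O)C(Cl)(Cl)Cl | starting material
3 | dichloroketene | ClC(Cl)=C=O | intermediate
4 | rac-7,7-dichloro-1,5-dimethylbicyclo[3.2.0]heptan-6-one (cis-fused; both enantiomers shown) | O=C1[C@@]2(C)CCC[C@@]2(C)C1(Cl)Cl.O=C1[C@]2(C)CCC[C@]2(C)C1(Cl)Cl | intermediate
5 | rac-1,5-dimethylbicyclo[3.2.0]heptan-6-one (cis-fused; both enantiomers shown) | O=C1[C@@]2(C)CCC[C@@]2(C)C1.O=C1[C@]2(C)CCC[C@]2(C)C1 | intermediate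
6 | (S)-N,S-dimethyl-S-phenylsulfoximine | C[S@@](=O)(=NC)c1ccccc1 | starting material
7 | {[(S)-N-methyl-S-phenylsulfonimidoyl]methyl}lithium | [Li]C[S@@](=O)(=NC)c1ccccc1 | intermediate
8 | (1S,5S,6R)-1,5-dimethyl-6-{[(S)-N-methyl-S-phenylsulfonimidoyl]methyl}bicyclo[3.2.0]heptan-6-ol | CN=[S@@](=O)(c1ccccc1)C[C@@]2(O)C[C@]3(C)CCC[C@]23C | intermediate
9 | (1S,5S)-1,5-dimethylbicyclo[3.2.0]heptan-6-one | O=C1[C@@]2(C)CCC[C@@]2(C)C1 | intermediate
10 | 2-bromo-5-methoxy-1,3-dimethylbenzene (4-bromo-3,5-dimethylanisole) | COc1cc(C)c(Br)c(C)c1 | starting material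
11 | 2-bromo-1-(bromomethyl)-5-methoxy-3-methylbenzene | COc1cc(C)c(Br)c(CBr)c1 | intermediate
12 | (S)-2-methylglycidol, [(2S)-2-methyloxiran-2-yl]methanol | C[C@]1(CO)CO1 | starting material
13 | (2-bromo-5-methoxy-3-methylbenzyl)magnesium bromide | COc1cc(C)c(Br)c(C[Mg]Br)c1 | intermediate
14 | (2R)-4-(2-bromo-5-methoxy-3-methylphenyl)-2-methylbutane-1,2-diol | COc1cc(C)c(Br)c(CC[C@](C)(CO)O)c1 | intermediate
15 | (2R)-4-(2-bromo-5-methoxy-3-methylphenyl)-2-hydroxy-2-methylbutyl 4-methylbenzenesulfonate | COc1cc(C)c(Br)c(CC[C@](C)(COS(=O)(=O)c2ccc(C)cc2)O)c1 | intermediate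
16 | (2R)-2-[2-(2-bromo-5-methoxy-3-methylphenyl)ethyl]-2-methyloxirane | COc1cc(C)c(Br)c(CC[C@]2(C)CO2)c1 | intermediate
17 | ethynyltrimethylsilane | C#C[Si](C)(C)C | starting material
18 | lithium (trimethylsilyl)acetylide | [Li]C#C[Si](C)(C)C | intermediate
19 | (3R)-1-(2-bromo-5-methoxy-3-methylphenyl)-3-methyl-6-(trimethylsilyl)hex-5-yn-3-ol | COc1cc(C)c(Br)c(CC[C@](C)(CC#C[Si](C)(C)C)O)c1 | intermediate
20 | trimethyl{3-[(2R)-6-methoxy-2,8-dimethyl-3,4-dihydro-2H-chromen-2-yl]prop-1-yn-1-yl}silane | COc1cc(C)c2c(c1)CC[C@](C)(CC#C[Si](C)(C)C)O2 | intermediate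
21 | {3-[(2R)-6-methoxy-2,8-dimethyl-3,4-dihydro-2H-chromen-2-yl]prop-1-yn-1-yl}lithium | COc1cc(C)c2c(c1)CC[C@](C)(CC#C[Li])O2 | intermediate
22 | (1S,5S,6S)-6-{3-[(2R)-6-methoxy-2,8-dimethyl-3,4-dihydro-2H-chromen-2-yl]prop-1-yn-1-yl}-1,5-dimethylbicyclo[3.2.0]heptan-6-ol | COc1cc(C)c2c(c1)CC[C@](C)(CC#C[C@@]3(O)C[C@]4(C)CCC[C@]34C)O2 | intermediate
23 | (2-methylallyl)magnesium chloride | CC(=C)C[Mg]Cl | starting material
24 | chloromagnesium alkoxide of the (Z)-alkenylmagnesium chloride from anti-addition to 22 (O–Mg–C chelate) | COc1cc(C)c2c(c1)CC[C@](C)(C/C([Mg]Cl)=C(\CC(C)=C)[C@@]3(O[Mg]Cl)C[C@]4(C)CCC[C@]34C)O2 | intermediate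
25 | (1S,5S,6R)-6-{(4Z)-5-iodo-6-[(2R)-6-methoxy-2,8-dimethyl-3,4-dihydro-2H-chromen-2-yl]-2-methylhexa-1,4-dien-4-yl}-1,5-dimethylbicyclo[3.2.0]heptan-6-ol | COc1cc(C)c2c(c1)CC[C@](C)(C/C(I)=C(\CC(C)=C)[C@@]3(O)C[C@]4(C)CCC[C@]34C)O2 | intermediate
26 | (4Z)-4-[(1S,5S,6R)-6-hydroxy-1,5-dimethylbicyclo[3.2.0]heptan-6-yl]-5-iodo-6-[(2R)-6-methoxy-2,8-dimethyl-3,4-dihydro-2H-chromen-2-yl]-2-methylhex-4-en-2-ol | COc1cc(C)c2c(c1)CC[C@](C)(C/C(I)=C(\CC(C)(C)O)[C@@]3(O)C[C@]4(C)CCC[C@]34C)O2 | intermediate
27 | spiro oxanickelacyclopentene from 26 (phosphine ligands on nickel omitted) | COc1cc(C)c2c(c1)CC[C@](C)(CC1=C(CC(C)(C)O)[C@@]3(O[Ni]1)C[C@]4(C)CCC[C@]34C)O2 | intermediate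
28 | seven-membered nickelacycloheptenone after β-carbon elimination (phosphine ligands on nickel omitted) | COc1cc(C)c2c(c1)CC[C@](C)(CC1=C(CC(C)(C)O)C(=O)[C@@]3(C)CCC[C@@]3(C)C[Ni]1)O2 | intermediate
29 | (3aS,7aS)-5-(2-hydroxy-2-methylpropyl)-6-{[(2R)-6-methoxy-2,8-dimethyl-3,4-dihydro-2H-chromen-2-yl]methyl}-3a,7a-dimethyl-1,2,3,3a,7,7a-hexahydro-4H-inden-4-one | COc1cc(C)c2c(c1)CC[C@](C)(CC1=C(CC(C)(C)O)C(=O)[C@@]3(C)CCC[C@@]3(C)C1)O2 | target

## Step count and risks

Total step count: 13. Longest linear sequence: 9 steps (steps 5–13, from 10).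

Steps most likely to fail:

1. Step 13 (Proposed new method). The catalytic cycle may stall after oxidative addition: β-carbon elimination from the chelated nickel alkoxide could be slower than protodehalogenation of the alkenyl–nickel bond, or iodide could poison the catalyst. The fallback uses the known nickel-catalysed intermolecular insertion of an alkyne into a cyclobutanone; it sets out from 20 and 9 and comes back at 29. The silyl group of 20 is removed (K2CO3, MeOH) to give the terminal alkyne (2R)-6-methoxy-2,8-dimethyl-2-(prop-2-yn-1-yl)-3,4-dihydro-2H-chromene F1. Its lithium acetylide (n-BuLi, then BF3·OEt2, THF, −78 °C) opens 2,2-dimethyloxirane to 6-[(2R)-6-methoxy-2,8-dimethyl-3,4-dihydro-2H-chromen-2-yl]-2-methylhex-4-yn-2-ol F2. F2 and 9 are then heated with Ni(cod)2 and PCy3 in toluene at 100 °C, which should give 29 directly. The two alkyne substituents are sterically alike, so the regioisomeric enone (3aS,7aS)-6-(2-hydroxy-2-methylpropyl)-5-{[(2R)-6-methoxy-2,8-dimethyl-3,4-dihydro-2H-chromen-2-yl]methyl}-3a,7a-dimethyl-1,2,3,3a,7,7a-hexahydro-4H-inden-4-one F3 is expected alongside and would have to be separated; this lack of regiocontrol is the reason this is not the main route.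

2. Step 11. The congested alkyne may resist carbometalation, or magnesium may not be held on the distal carbon, which would erode regio- and geometric control. The fallback sets out from 22 and comes back at 29; it puts hydrogen on the proximal carbon first and brings in the side chain after ring expansion. trans-Hydroalumination of 22 with NaAlH2(OCH2CH2OMe)2 (THF, 0 °C → rt) and iodinolysis should give (1S,5S,6S)-6-{(1Z)-2-iodo-3-[(2R)-6-methoxy-2,8-dimethyl-3,4-dihydro-2H-chromen-2-yl]prop-1-en-1-yl}-1,5-dimethylbicyclo[3.2.0]heptan-6-ol F4. Ring expansion under the conditions of step 13 should give (3aS,7aS)-6-{[(2R)-6-methoxy-2,8-dimethyl-3,4-dihydro-2H-chromen-2-yl]methyl}-3a,7a-dimethyl-1,2,3,3a,7,7a-hexahydro-4H-inden-4-one F5. α-Iodination (I2, pyridine, CH2Cl2) should give (3aS,7aS)-5-iodo-6-{[(2R)-6-methoxy-2,8-dimethyl-3,4-dihydro-2H-chromen-2-yl]methyl}-3a,7a-dimethyl-1,2,3,3a,7,7a-hexahydro-4H-inden-4-one F6. Stille coupling with tributyl(2-methylallyl)stannane (Pd(PPh3)4, CuI, DMF, 60 °C) should give (3aS,7aS)-6-{[(2R)-6-methoxy-2,8-dimethyl-3,4-dihydro-2H-chromen-2-yl]methyl}-3a,7a-dimethyl-5-(2-methylprop-2-en-1-yl)-1,2,3,3a,7,7a-hexahydro-4H-inden-4-one F7. Mukaiyama hydration under the conditions of step 12 then gives 29.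

3. Step 3. Poor facial selectivity in the addition would give four adducts and an inefficient separation, and thermal reversal of a cyclobutanol adduct in step 4 may be sluggish. The fallback sets out from 5 and comes back at 9; it uses a C2-symmetric ketal, which creates no new stereocentre, so only two diastereomers can form. Ketalisation of 5 with (2R,3R)-butane-2,3-diol (TsOH, benzene, reflux, water removal) and separation of the two ketals by chromatography or crystallisation gives the (4R,5R)-4,5-dimethyl-1,3-dioxolane spiro ketal of (1S,5S)-1,5-dimethylbicyclo[3.2.0]heptan-6-one F8. Hydrolysis (aq. HCl, acetone, rt) returns 9.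

## Further compounds

F1 | step 13 | (2R)-6-methoxy-2,8-dimethyl-2-(prop-2-yn-1-yl)-3,4-dihydro-2H-chromene | COc1cc(C)c2c(c1)CC[C@](C)(CC#C)O2
F2 | step 13 | 6-[(2R)-6-methoxy-2,8-dimethyl-3,4-dihydro-2H-chromen-2-yl]-2-methylhex-4-yn-2-ol | COc1cc(C)c2c(c1)CC[C@](C)(CC#CCC(C)(C)O)O2
F3 | step 13 | (3aS,7aS)-6-(2-hydroxy-2-methylpropyl)-5-{[(2R)-6-methoxy-2,8-dimethyl-3,4-dihydro-2H-chromen-2-yl]methyl}-3a,7a-dimethyl-1,2,3,3a,7,7a-hexahydro-4H-inden-4-one | COc1cc(C)c2c(c1)CC[C@](C)(CC1=C(CC(C)(C)O)C[C@]3(C)CCC[C@]3(C)C1=O)O2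
F4 | step 11 | (1S,5S,6S)-6-{(1Z)-2-iodo-3-[(2R)-6-methoxy-2,8-dimethyl-3,4-dihydro-2H-chromen-2-yl]prop-1-en-1-yl}-1,5-dimethylbicyclo[3.2.0]heptan-6-ol | COc1cc(C)c2c(c1)CC[C@](C)(C/C(I)=C/[C@@]3(O)C[C@]4(C)CCC[C@]34C)O2
F5 | step 11 | (3aS,7aS)-6-{[(2R)-6-methoxy-2,8-dimethyl-3,4-dihydro-2H-chromen-2-yl]methyl}-3a,7a-dimethyl-1,2,3,3a,7,7a-hexahydro-4H-inden-4-one | COc1cc(C)c2c(c1)CC[C@](C)(CC1=CC(=O)[C@@]3(C)CCC[C@@]3(C)C1)O2
F6 | step 11 | (3aS,7aS)-5-iodo-6-{[(2R)-6-methoxy-2,8-dimethyl-3,4-dihydro-2H-chromen-2-yl]methyl}-3a,7a-dimethyl-1,2,3,3a,7,7a-hexahydro-4H-inden-4-one | COc1cc(C)c2c(c1)CC[C@](C)(CC1=C(I)C(=O)[C@@]3(C)CCC[C@@]3(C)C1)O2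
F7 | step 11 | (3aS,7aS)-6-{[(2R)-6-methoxy-2,8-dimethyl-3,4-dihydro-2H-chromen-2-yl]methyl}-3a,7a-dimethyl-5-(2-methylprop-2-en-1-yl)-1,2,3,3a,7,7a-hexahydro-4H-inden-4-one | COc1cc(C)c2c(c1)CC[C@](C)(CC1=C(CC(C)=C)C(=O)[C@@]3(C)CCC[C@@]3(C)C1)O2
F8 | step 3 | (4R,5R)-4,5-dimethyl-1,3-dioxolane spiro ketal of (1S,5S)-1,5-dimethylbicyclo[3.2.0]heptan-6-one | C[C@H]1OC2(C[C@]3(C)CCC[C@]23C)O[C@@H]1C
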